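**Retrosynthetic overview**

1. Atom labels: ring B is C1=C10–C2(=O)–C3–C4(Me2)–C5; ring A is C5–C6–C7–C8(HMe)–C9(Me)(chain)–C10; the chain is C11–C16 with C13 bearing the CH2O group and C16 the furan.
2. Target ⇐ O-sulfation and desilylation ⇐ ring B closed last by intramolecular aldol condensation (C1=C10) of a 1,5-diketone.
3. 1,5-Diketone ⇐ C4–C5 bond by Mukaiyama–Michael addition of a ring A enol silane to mesityl oxide; the enol silane comes from a one-carbon ring expansion (1,2-alkyl shift, C5 inserted) of a 2,2,3-trisubstituted cyclopentanone.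
4. Cyclopentanone ⇐ asymmetric methyl conjugate addition and enolate methylation (C8, C9) of a 2-alkylcyclopent-2-enone ⇐ B-alkyl Suzuki coupling (C9–C11) of 2-iodocyclopent-2-en-1-one with a side-chain alkene.
5. Side-chain alkene ⇐ organocatalytic α-hydroxymethylation (C13) and Wittig reaction of 5-(furan-3-yl)pentanal ⇐ 3-bromofuran, a butenyl Grignard reagent and CO; ring order: furan (bought) → five-membered precursor of ring A → six-membered ring A → ring B.

Assumption: the target is taken as the free hydrogen sulfate exactly as drawn (handled cold or kept as its sodium salt); TBDPS means tert-butyl(diphenyl)silyl.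

**Route**

Step 1
Reactants: 1 3-bromofuran; 2 but-3-en-1-ylmagnesium bromide
Product: 3 3-(but-3-en-1-yl)furan
Conditions: NiCl2(dppp) (2 mol %), Et2O, 0 °C → reflux
Reagents that add atoms: none
Why: Kumada cross-coupling, in which zerovalent nickel formed from NiCl2(dppp) inserts into the furyl C–Br bond and the chelating diphosphine makes reductive elimination faster than β-hydride loss, so the primary alkyl group is joined without touching the terminal alkene (no stereocentre).

Step 2
Reactants: 3 3-(but-3-en-1-yl)furan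
Product: 4 5-(furan-3-yl)pentanal
Conditions: Rh(acac)(CO)2 (0.5 mol %), Xantphos, CO/H2 (1:1, 10 bar), toluene, 80 °C
Reagents that add atoms: carbon monoxide, [C-]#[O+]
Why: Linear-selective hydroformylation, in which the wide-bite-angle diphosphine on Rh(acac)(CO)2 enforces anti-Markovnikov insertion of the terminal alkene (linear:branched above 20:1) while the aromatic furan stays inert (no stereocentre).

Step 3
Reactants: 4 5-(furan-3-yl)pentanal
Product: 6 (2R)-2-({[tert-butyl(diphenyl)silyl]oxy}methyl)-5-(furan-3-yl)pentanal, via hydroxymethyl aldehyde 5 (not isolated)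
Conditions: aq. HCHO (37 %), (S)-2-[diphenyl(trimethylsilyloxy)methyl]pyrrolidine (10 mol %), pH 7 phosphate buffer, toluene, rt; organic phase dried; then t-BuPh2SiCl, imidazole, CH2Cl2, 0 °C
Reagents that add atoms: formaldehyde, C=O; tert-butyl(chloro)diphenylsilane, CC(C)(C)[Si](Cl)(c1ccccc1)c1ccccc1
Why: Enamine-catalysed α-hydroxymethylation (organocatalytic cross-aldol with formaldehyde), in which the E-enamine is attacked on the face remote from the CPh2OSiMe3 group so that C13 is set as (R) in 5 (typically above 90 % ee for linear aldehydes), and immediate O-silylation prevents hemiacetal formation and retro-aldol.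

Step 4
Reactants: 6 (2R)-silyloxymethyl aldehyde
Product: 7 tert-butyl{[(2S)-2-ethenyl-5-(furan-3-yl)pentyl]oxy}diphenylsilane
Conditions: Ph3PCH3Br, KN(SiMe3)2, THF, 0 °C; then 6, −78 → 0 °C
Reagents that add atoms: methyltriphenylphosphonium bromide, C[P+](c1ccccc1)(c1ccccc1)c1ccccc1.[Br-]
Why: Wittig methylenation, in which the unstabilised ylide adds to the aldehyde at low temperature faster than it enolises it and the silyloxy group is too poor a leaving group for β-elimination, so C13 is untouched (its descriptor becomes S only because the priorities change).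

Step 5
Reactants: 7 (2S)-alkene; 8 2-iodocyclopent-2-en-1-one
Product: 10 2-[(3S)-3-({[tert-butyl(diphenyl)silyl]oxy}methyl)-6-(furan-3-yl)hexyl]cyclopent-2-en-1-one, via alkylborane 9 (not isolated)
Conditions: 9-BBN, THF, rt; then 8, PdCl2(dppf) (5 mol %), AsPh3, Cs2CO3, DMF/H2O, rt
Reagents that add atoms: none
Why: Anti-Markovnikov hydroboration followed by B-alkyl Suzuki–Miyaura coupling with an α-iodoenone, a well-used pairing that forms the C9–C11 bond under mild base without involving the C13 stereocentre.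

Step 6
Reactants: 10 2-alkylcyclopent-2-en-1-one
Product: 12 (2R,3R)-2-[(3S)-3-({[tert-butyl(diphenyl)silyl]oxy}methyl)-6-(furan-3-yl)hexyl]-2,3-dimethylcyclopentan-1-one, via magnesium enolate 11 (not isolated)
Conditions: MeMgBr, Cu(OTf)2 (3 mol %), C2-symmetric chiral imidazolinium tetrafluoroborate (N-heterocyclic carbene precursor, 4 mol %), Et2O, −30 °C; then MeI, DMPU, −30 → 0 °C
Reagents that add atoms: methylmagnesium bromide, C[Mg]Br; iodomethane, CI
Why: Copper-catalysed asymmetric conjugate addition with enolate alkylation, in which the carbene complex formed from Cu(OTf)2 delivers methyl to one face of C8 (ligand enantiomer chosen for 3R) and the flat cyclopentenolate 11 is then methylated anti to that methyl, so C9 becomes quaternary with the two methyls trans and the chain cis to the C8 methyl (2R,3R), a facial bias that is stronger in the five-membered than in the six-membered enolate.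

Step 7
Reactants: 12 (2R,3R)-cyclopentanone; 13 4-methylpent-3-en-2-one (mesityl oxide)
Product: 16 (2R,3R,6S)-2-[(3S)-3-({[tert-butyl(diphenyl)silyl]oxy}methyl)-6-(furan-3-yl)hexyl]-2,3-dimethyl-6-(2-methyl-4-oxopentan-2-yl)cyclohexan-1-one, via β-ketosilane 14 (not isolated), via enol silane 15 (not isolated)
Conditions: Me3SiCHN2, Sc(OTf)3 (10 mol %), toluene, 0 → 40 °C; volatiles removed; then 13, TiCl4, CH2Cl2, −78 °C; H2O quench
Reagents that add atoms: (trimethylsilyl)diazomethane, C[Si](C)(C)C=[N+]=[N-]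
Why: Proposed new method: a one-flask homologative Mukaiyama–Michael reaction in which the diazo carbon adds to Sc(OTf)3-activated 12, the less hindered CH2 (C6) rather than quaternary C9 makes the 1,2-shift with loss of N2 and so expands the five- to the six-membered ring A (C5 enters as a CH–SiMe3 unit), β-ketosilane 14 isomerises by 1,3 C→O silyl shift to the single enol silane regioisomer 15, and TiCl4-activated mesityl oxide then attacks C5 from the face opposite the C9 CH2 chain and the C8 methyl (avoiding 1,3-diaxial and flagpole contacts) to form the C5–C4 bond and the (6S) centre with moderate to good selectivity; the closest known reactions are Lewis-acid-catalysed Me3SiCHN2 ring expansions of cycloalkanones to β-ketosilanes or enol silanes and the TiCl4-mediated Mukaiyama–Michael addition to mesityl oxide, which have not been combined nor shown on an α-quaternary cyclopentanone.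

Step 8
Reactants: 16 1,5-diketone
Product: 17 (4aS,7R,8R)-8-[(3S)-3-({[tert-butyl(diphenyl)silyl]oxy}methyl)-6-(furan-3-yl)hexyl]-4,4,7,8-tetramethyl-4,4a,5,6,7,8-hexahydronaphthalen-2(3H)-one
Conditions: KOtBu (0.3 equiv), t-BuOH/THF, 50 °C
Reagents that add atoms: none
Why: Intramolecular aldol condensation (the ring-closing half of a Robinson annulation), in which only the methyl ketone enolate (C1) can reach C10 through a six-membered transition state and E1cB loss of water gives the conjugated C1=C10 enone, while C5 keeps its configuration because enolising it would require a badly strained tetrasubstituted enolate flanked by two quaternary carbons.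

Step 9
Reactants: 17 silyl-protected enone
Product: 18 (4aS,7R,8R)-8-[(3S)-6-(furan-3-yl)-3-(hydroxymethyl)hexyl]-4,4,7,8-tetramethyl-4,4a,5,6,7,8-hexahydronaphthalen-2(3H)-one
Conditions: Bu4NF, THF, rt
Reagents that add atoms: none
Why: Fluoride-mediated desilylation driven by the strong Si–F bond frees the primary alcohol without affecting the enone, the furan or any stereocentre.

Step 10
Reactants: 18 primary alcohol
Product: 19 (2S)-5-(furan-3-yl)-2-{2-[(1R,2R,4aS)-1,2,5,5-tetramethyl-7-oxo-1,2,3,4,4a,5,6,7-octahydronaphthalen-1-yl]ethyl}pentyl hydrogen sulfate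
Conditions: SO3·pyridine, pyridine, 0 °C → rt; cold aqueous work-up at pH 2, n-BuOH extraction
Reagents that add atoms: sulfur trioxide pyridine complex, O=S(=O)([O-])[n+]1ccccc1
Why: O-Sulfation of an unhindered primary alcohol with the mild SO3·pyridine complex, which at room temperature sulfonates neither the 3-alkylfuran nor the enone and touches no stereocentre.

**Compound list**

1 | 3-bromofuran | Brc1ccoc1 | starting material
2 | but-3-en-1-ylmagnesium bromide | C=CCC[Mg]Br | starting material
3 | 3-(but-3-en-1-yl)furan | C=CCCc1ccoc1 | intermediate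
4 | 5-(furan-3-yl)pentanal | O=CCCCCc1ccoc1 | intermediate
5 | (2R)-5-(furan-3-yl)-2-(hydroxymethyl)pentanal | O=C[C@H](CCCc1ccoc1)CO | intermediate
6 | (2R)-2-({[tert-butyl(diphenyl)silyl]oxy}methyl)-5-(furan-3-yl)pentanal | O=C[C@H](CCCc1ccoc1)CO[Si](c1ccccc1)(c1ccccc1)C(C)(C)C | intermediate
7 | tert-butyl{[(2S)-2-ethenyl-5-(furan-3-yl)pentyl]oxy}diphenylsilane | C=C[C@H](CCCc1ccoc1)CO[Si](c1ccccc1)(c1ccccc1)C(C)(C)C | intermediate
8 | 2-iodocyclopent-2-en-1-one | O=C1CCC=C1I | starting material
9 | 9-[(3R)-3-({[tert-butyl(diphenyl)silyl]oxy}methyl)-6-(furan-3-yl)hexyl]-9-borabicyclo[3.3.1]nonane | C1CCC2CCCC1B2CC[C@H](CCCc1ccoc1)CO[Si](c1ccccc1)(c1ccccc1)C(C)(C)C | intermediate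
10 | 2-[(3S)-3-({[tert-butyl(diphenyl)silyl]oxy}methyl)-6-(furan-3-yl)hexyl]cyclopent-2-en-1-one | O=C1CCC=C1CC[C@H](CCCc1ccoc1)CO[Si](c1ccccc1)(c1ccccc1)C(C)(C)C | intermediate
11 | bromo({(3R)-2-[(3S)-3-({[tert-butyl(diphenyl)silyl]oxy}methyl)-6-(furan-3-yl)hexyl]-3-methylcyclopent-1-en-1-yl}oxy)magnesium | C[C@@H]1CCC(O[Mg]Br)=C1CC[C@H](CCCc1ccoc1)CO[Si](c1ccccc1)(c1ccccc1)C(C)(C)C | intermediate
12 | (2R,3R)-2-[(3S)-3-({[tert-butyl(diphenyl)silyl]oxy}methyl)-6-(furan-3-yl)hexyl]-2,3-dimethylcyclopentan-1-one | C[C@@H]1CCC(=O)[C@]1(C)CC[C@H](CCCc1ccoc1)CO[Si](c1ccccc1)(c1ccccc1)C(C)(C)C | intermediate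
13 | 4-methylpent-3-en-2-one (mesityl oxide) | CC(=O)C=C(C)C | starting material
14 | (2R,3R)-2-[(3S)-3-({[tert-butyl(diphenyl)silyl]oxy}methyl)-6-(furan-3-yl)hexyl]-2,3-dimethyl-6-(trimethylsilyl)cyclohexan-1-one (both C6 epimers) | C[C@@H]1CCC([Si](C)(C)C)C(=O)[C@]1(C)CC[C@H](CCCc1ccoc1)CO[Si](c1ccccc1)(c1ccccc1)C(C)(C)C | intermediate
15 | {[(5R,6R)-6-[(3S)-3-({[tert-butyl(diphenyl)silyl]oxy}methyl)-6-(furan-3-yl)hexyl]-5,6-dimethylcyclohex-1-en-1-yl]oxy}(trimethyl)silane | C[C@@H]1CCC=C(O[Si](C)(C)C)[C@]1(C)CC[C@H](CCCc1ccoc1)CO[Si](c1ccccc1)(c1ccccc1)C(C)(C)C | intermediate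
16 | (2R,3R,6S)-2-[(3S)-3-({[tert-butyl(diphenyl)silyl]oxy}methyl)-6-(furan-3-yl)hexyl]-2,3-dimethyl-6-(2-methyl-4-oxopentan-2-yl)cyclohexan-1-one | C[C@@H]1CC[C@@H](C(C)(C)CC(C)=O)C(=O)[C@]1(C)CC[C@H](CCCc1ccoc1)CO[Si](c1ccccc1)(c1ccccc1)C(C)(C)C | intermediate
17 | (4aS,7R,8R)-8-[(3S)-3-({[tert-butyl(diphenyl)silyl]oxy}methyl)-6-(furan-3-yl)hexyl]-4,4,7,8-tetramethyl-4,4a,5,6,7,8-hexahydronaphthalen-2(3H)-one | C[C@@H]1CC[C@@H]2C(=CC(=O)CC2(C)C)[C@]1(C)CC[C@H](CCCc1ccoc1)CO[Si](c1ccccc1)(c1ccccc1)C(C)(C)C | intermediate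
18 | (4aS,7R,8R)-8-[(3S)-6-(furan-3-yl)-3-(hydroxymethyl)hexyl]-4,4,7,8-tetramethyl-4,4a,5,6,7,8-hexahydronaphthalen-2(3H)-one | C[C@@H]1CC[C@@H]2C(=CC(=O)CC2(C)C)[C@]1(C)CC[C@H](CCCc1ccoc1)CO | intermediate
19 | (2S)-5-(furan-3-yl)-2-{2-[(1R,2R,4aS)-1,2,5,5-tetramethyl-7-oxo-1,2,3,4,4a,5,6,7-octahydronaphthalen-1-yl]ethyl}pentyl hydrogen sulfate | C[C@@H]1CC[C@@H]2C(=CC(=O)CC2(C)C)[C@]1(C)CC[C@H](CCCc1ccoc1)COS(=O)(=O)O | target

**Step count and risks**

Total step count: 10. Longest linear sequence: 10 (steps 1 to 10, fully linear from 1).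

Most at risk is step 7, the proposed new step. The hindered cyclopentanone may homologate slowly, some migration of the quaternary carbon or epoxide formation may compete, the enol silane may be lost by protodesilylation, the furan may be alkylated by TiCl4-activated mesityl oxide, and the facial selectivity at C5 is only predicted. The fallback uses known chemistry and buys the six-membered ring instead of making it by homologation; it sets out from alkene 7 (through its 9-BBN adduct 9) and returns to the route at enol silane 15. Borane 9 is coupled under the step 5 conditions with commercial 2-iodocyclohex-2-en-1-one to give 2-[(3S)-3-({[tert-butyl(diphenyl)silyl]oxy}methyl)-6-(furan-3-yl)hexyl]cyclohex-2-en-1-one F1. The step 6 protocol (MeMgBr, Cu(OTf)2 and the chiral carbene ligand, then MeI and DMPU) gives, through the bromomagnesium enolate bromo({(3R)-2-[(3S)-3-({[tert-butyl(diphenyl)silyl]oxy}methyl)-6-(furan-3-yl)hexyl]-3-methylcyclohex-1-en-1-yl}oxy)magnesium F2, the ketone (2R,3R)-2-[(3S)-3-({[tert-butyl(diphenyl)silyl]oxy}methyl)-6-(furan-3-yl)hexyl]-2,3-dimethylcyclohexan-1-one F3. Because F3 can enolise only toward C5, Me3SiOTf and Et3N in CH2Cl2 at 0 °C convert it into 15, and mesityl oxide with TiCl4 at −78 °C then gives 16 as in the second half of step 7.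

Second is step 6, where uncatalysed 1,2-addition of the Grignard reagent, a modest ee at C8 (which would appear as a hard-to-separate diastereomer because C13 is already fixed) or a sluggish magnesium enolate methylation could lower the yield. The fallback separates the two C–C bond formations through an isolated enol silane; it sets out from enone 10 and returns at ketone 12. Conjugate addition of Me3Al with Cu(O2CC4H3S) (copper thiophene-2-carboxylate, 5 mol %) and a chiral phosphoramidite in Et2O at −30 °C, followed by trapping of the aluminium enolate with Me3SiOTf, gives trimethyl({(3R)-2-[(3S)-3-({[tert-butyl(diphenyl)silyl]oxy}methyl)-6-(furan-3-yl)hexyl]-3-methylcyclopent-1-en-1-yl}oxy)silane F4, which can be purified and assayed for ee. MeLi in THF at 0 °C then releases lithium (3R)-2-[(3S)-3-({[tert-butyl(diphenyl)silyl]oxy}methyl)-6-(furan-3-yl)hexyl]-3-methylcyclopent-1-en-1-olate F5, and MeI with DMPU methylates it anti to the C8 methyl to give 12.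

Third is step 8, because the C10 ketone lies between a quaternary and a heavily substituted carbon and the Michael adduct of mesityl oxide can revert by retro-Michael cleavage under equilibrating base. The fallback replaces the thermodynamic condensation by a kinetic, irreversible aldol addition and a separate dehydration; it sets out from diketone 16 and returns at enone 17. LiN(iPr)2 in THF at −78 °C removes a proton only from the methyl group, and warming to −20 °C closes ring B to the aldol (4aS,7R,8R)-8-[(3S)-3-({[tert-butyl(diphenyl)silyl]oxy}methyl)-6-(furan-3-yl)hexyl]-8a-hydroxy-4,4,7,8-tetramethyl-3,4,4a,5,6,7,8,8a-octahydronaphthalen-2(1H)-one F6 (configuration at C8a as formed). Burgess reagent in benzene at 50 °C then eliminates toward the acidic C1–H to give 17 without touching C5.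

**Further compounds**

F1 | step 7 | 2-[(3S)-3-({[tert-butyl(diphenyl)silyl]oxy}methyl)-6-(furan-3-yl)hexyl]cyclohex-2-en-1-one | O=C1CCCC=C1CC[C@H](CCCc1ccoc1)CO[Si](c1ccccc1)(c1ccccc1)C(C)(C)C
F2 | step 7 | bromo({(3R)-2-[(3S)-3-({[tert-butyl(diphenyl)silyl]oxy}methyl)-6-(furan-3-yl)hexyl]-3-methylcyclohex-1-en-1-yl}oxy)magnesium | C[C@@H]1CCCC(O[Mg]Br)=C1CC[C@H](CCCc1ccoc1)CO[Si](c1ccccc1)(c1ccccc1)C(C)(C)C
F3 | step 7 | (2R,3R)-2-[(3S)-3-({[tert-butyl(diphenyl)silyl]oxy}methyl)-6-(furan-3-yl)hexyl]-2,3-dimethylcyclohexan-1-one | C[C@@H]1CCCC(=O)[C@]1(C)CC[C@H](CCCc1ccoc1)CO[Si](c1ccccc1)(c1ccccc1)C(C)(C)C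
F4 | step 6 | trimethyl({(3R)-2-[(3S)-3-({[tert-butyl(diphenyl)silyl]oxy}methyl)-6-(furan-3-yl)hexyl]-3-methylcyclopent-1-en-1-yl}oxy)silane | C[C@@H]1CCC(O[Si](C)(C)C)=C1CC[C@H](CCCc1ccoc1)CO[Si](c1ccccc1)(c1ccccc1)C(C)(C)C
F5 | step 6 | lithium (3R)-2-[(3S)-3-({[tert-butyl(diphenyl)silyl]oxy}methyl)-6-(furan-3-yl)hexyl]-3-methylcyclopent-1-en-1-olate | C[C@@H]1CCC(O[Li])=C1CC[C@H](CCCc1ccoc1)CO[Si](c1ccccc1)(c1ccccc1)C(C)(C)C
F6 | step 8 | (4aS,7R,8R)-8-[(3S)-3-({[tert-butyl(diphenyl)silyl]oxy}methyl)-6-(furan-3-yl)hexyl]-8a-hydroxy-4,4,7,8-tetramethyl-3,4,4a,5,6,7,8,8a-octahydronaphthalen-2(1H)-one | C[C@@H]1CC[C@@H]2C(O)(CC(=O)CC2(C)C)[C@]1(C)CC[C@H](CCCc1ccoc1)CO[Si](c1ccccc1)(c1ccccc1)C(C)(C)C
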